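**Retrosynthetic overview**
1. Target 24 ⇐ seco acid 22: one acid step hydrolyses both acetals, closes ring B (C7 aldehyde onto C8) and traps the benzylic C7 cation with the C20 acid to give the lactone.
2. 22 ⇐ aldehyde 20 (acetylation, Pinnick oxidation). 20 ⇐ Z-allylic alcohol 19 by a hydrogen-atom-transfer-initiated closure of ring A that ends in a 1,2-aryl shift from C20 to C10; the C20 carbinol controls C5 and C10.
3. 19 ⇐ propargylic alcohol 13 (anti-carbomagnesiation/iodination, then Negishi coupling); 13 ⇐ aldehyde 10 + ethynyltrimethylsilane (asymmetric alkynylation).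
4. 10 ⇐ catechol: acetonide, two ortho-lithiations (isopropenyl, then CHO) and an asymmetric hydroboration that sets C15.
5. Ring order: C (catechol) → A (key step) → B and lactone (last step).

Assumptions: 14 and 18 (0.5 M in THF) are catalogue items. In steps 3 and 5 the ligand enantiomer that gives the drawn configuration is used. Carbon labels C1–C20 are abietane numbering. Nothing in the route has been run; step 8 is a proposed reaction.

**Step 1**
Reactants: 1 catechol
Product: 2 2,2-dimethyl-1,3-benzodioxole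
Conditions: 2,2-dimethoxypropane, TsOH (cat.), PhMe, reflux (MeOH removed)
Reagents that add atoms: 2,2-dimethoxypropane, COC(C)(C)OC
Why: Acid-catalysed transketalisation gives the catechol acetonide, which survives organolithiums and oxidants, directs ortho-lithiation and later leaves as acetone.

**Step 2**
Reactants: 2 2,2-dimethyl-1,3-benzodioxole; 3 2-bromopropene
Product: 6 2,2-dimethyl-4-(prop-1-en-2-yl)-1,3-benzodioxole, via aryllithium 4 (not isolated), via arylzinc chloride 5 (not isolated)
Conditions: n-BuLi, TMEDA, THF, −20 → 0 °C; ZnCl2, 0 °C → rt; 3, Pd(PPh3)4 (3 mol%), 55 °C (sealed vessel)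
Reagents that add atoms: n-butyllithium, [Li]CCCC (lithium of 4 only); zinc chloride, Cl[Zn]Cl (zinc and chlorine of 5 only)
Why: Directed ortho-metalation next to the ring oxygen, transmetalation to zinc and Negishi coupling with the vinyl bromide on zerovalent palladium.

**Step 3**
Reactants: 6 2,2-dimethyl-4-(prop-1-en-2-yl)-1,3-benzodioxole
Product: 8 (2S)-2-(2,2-dimethyl-1,3-benzodioxol-4-yl)propan-1-ol, via pinacol boronate 7 (not isolated)
Conditions: HBpin (1.2 equiv), CoCl2·IPO (2 mol%; IPO = chiral iminopyridine–oxazoline ligand), NaBHEt3 (6 mol%), THF, rt; then NaOH, H2O2, 0 °C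
Reagents that add atoms: pinacolborane, CC1(C)OBOC1(C)C (boron unit of 7 only); hydrogen peroxide, OO (oxygen of 8)
Why: Cobalt-hydride-catalysed anti-Markovnikov asymmetric hydroboration of a 1,1-disubstituted aryl alkene, in which the ligand selects the alkene face and sets C15, followed by oxidation of the primary C–B bond, which does not touch the stereocentre (the descriptor changes from R in 7 to S in 8 only through the priority change).

**Step 4**
Reactants: 8 (2S)-2-(2,2-dimethyl-1,3-benzodioxol-4-yl)propan-1-ol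
Product: 10 7-[(2S)-1-hydroxypropan-2-yl]-2,2-dimethyl-1,3-benzodioxole-4-carbaldehyde, via dilithio species 9 (not isolated)
Conditions: n-BuLi (2.4 equiv), TMEDA, THF, −78 → 0 °C; DMF, −78 °C → rt; H2O
Reagents that add atoms: n-butyllithium, [Li]CCCC (lithium of 9 only); N,N-dimethylformamide, CN(C)C=O (formyl group of 10)
Why: Directed ortho-metalation: after O-deprotonation the second equivalent lithiates the only remaining position ortho to a ring oxygen and DMF formylates it (this carbon becomes C20); C15 is not touched.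

**Step 5**
Reactants: 10 7-[(2S)-1-hydroxypropan-2-yl]-2,2-dimethyl-1,3-benzodioxole-4-carbaldehyde; 11 ethynyltrimethylsilane
Product: 13 (2S)-2-{7-[(1S)-1-hydroxyprop-2-yn-1-yl]-2,2-dimethyl-1,3-benzodioxol-4-yl}propan-1-ol, via silylalkynol 12 (not isolated)
Conditions: 11 (3 equiv), Me2Zn (3.5 equiv), ProPhenol ligand (10 mol%), Ph3PO (20 mol%), PhMe, 0 °C; H2O; then K2CO3, MeOH, rt
Reagents that add atoms: none
Why: Catalytic enantioselective alkynylzinc addition to an aryl aldehyde (ProPhenol–zinc alkynylation) sets the C20 carbinol by catalyst control, independent of remote C15; basic methanolysis removes the alkynyl silyl group, which changes the descriptor from R in 12 to S in 13 without changing the centre.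

**Step 6**
Reactants: 13 (2S)-2-{7-[(1S)-1-hydroxyprop-2-yn-1-yl]-2,2-dimethyl-1,3-benzodioxol-4-yl}propan-1-ol; 14 5-bromo-2-methylpent-1-ene
Product: 17 (2S)-2-{7-[(1R,2Z)-1-hydroxy-3-iodo-2-(4-methylpent-4-en-1-yl)prop-2-en-1-yl]-2,2-dimethyl-1,3-benzodioxol-4-yl}propan-1-ol, via Grignard reagent 15 (not isolated), via alkenylmagnesium species 16 (not isolated)
Conditions: 14, Mg, THF → 15 (4.5 equiv); 13, CuI (15 mol%), THF/Et2O, −20 → 35 °C; I2, −30 → 0 °C; H2O, aq. Na2S2O3 wash
Reagents that add atoms: magnesium, [Mg] (magnesium of 15 and 16 only); iodine, [I][I]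
Why: Duboudin-type copper-catalysed anti-carbomagnesiation of a propargylic alkoxide puts the alkyl group on the internal alkyne carbon and magnesium on the terminal carbon, held cis to the carbinol by O–Mg chelation; iodinolysis with retention gives the Z-iodide and the carbinol centre is spatially unchanged (the descriptor changes to R only because iodine raises the alkenyl priority).

**Step 7**
Reactants: 17 (2S)-2-{7-[(1R,2Z)-1-hydroxy-3-iodo-2-(4-methylpent-4-en-1-yl)prop-2-en-1-yl]-2,2-dimethyl-1,3-benzodioxol-4-yl}propan-1-ol; 18 bromo(1,3-dioxolan-2-ylmethyl)zinc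
Product: 19 (2S)-2-{7-[(1S,2Z)-4-(1,3-dioxolan-2-yl)-1-hydroxy-2-(4-methylpent-4-en-1-yl)but-2-en-1-yl]-2,2-dimethyl-1,3-benzodioxol-4-yl}propan-1-ol
Conditions: 18 (3.5 equiv), PdCl2(dppf) (5 mol%), THF, 45 °C
Reagents that add atoms: none
Why: Negishi sp2–sp3 coupling with retention of alkene geometry places the C6–C7 acetal unit cis to the carbinol carbon, the geometry the next step needs.

**Step 8**
Reactants: 19 (2S)-2-{7-[(1S,2Z)-4-(1,3-dioxolan-2-yl)-1-hydroxy-2-(4-methylpent-4-en-1-yl)but-2-en-1-yl]-2,2-dimethyl-1,3-benzodioxol-4-yl}propan-1-ol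
Product: 20 (1R,2S)-2-(1,3-dioxolan-2-ylmethyl)-1-{7-[(2S)-1-hydroxypropan-2-yl]-2,2-dimethyl-1,3-benzodioxol-4-yl}-3,3-dimethylcyclohexane-1-carbaldehyde
Conditions: Co(salen′) (5 mol%, racemic, divalent cobalt; salen′ = N,N′-bis(3,5-di-tert-butylsalicylidene)-1,2-cyclohexanediaminate), N-fluoro-2,4,6-trimethylpyridinium tetrafluoroborate (1.3 equiv), PhSiH3 (1.3 equiv), acetone (0.02 M), 0 °C; aq. NaOH wash
Reagents that add atoms: none
Why: Proposed new method: a cobalt hydride transfers a hydrogen atom only to the 1,1-disubstituted alkene, the tertiary C4 radical is oxidised through a tetravalent alkylcobalt to a cation equivalent that is captured 6-endo at C5 by the Z-trisubstituted alkene in a chair transition state, and the developing C10 cation is quenched by an anti 1,2-shift of the electron-rich aryl group from the carbinol carbon (semipinacol rearrangement) to give the aldehyde; A(1,3) strain holds the C20–H bond in the alkene plane, so the aryl group shields one face, C4 adds to the other and the (S)-carbinol is relayed to C5 (S) and C10 (R); the closest known reactions are cobalt-catalysed hydrogen-atom-transfer radical–polar crossover polyene cyclisations and hydrogen-atom-transfer-triggered semipinacol rearrangements of allylic alcohols.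

**Step 9**
Reactants: 20 (1R,2S)-2-(1,3-dioxolan-2-ylmethyl)-1-{7-[(2S)-1-hydroxypropan-2-yl]-2,2-dimethyl-1,3-benzodioxol-4-yl}-3,3-dimethylcyclohexane-1-carbaldehyde
Product: 21 (2S)-2-{7-[(1R,2S)-2-(1,3-dioxolan-2-ylmethyl)-1-formyl-3,3-dimethylcyclohexyl]-2,2-dimethyl-1,3-benzodioxol-4-yl}propyl acetate
Conditions: Ac2O, pyridine, DMAP (cat.), CH2Cl2, 0 °C → rt
Reagents that add atoms: acetic anhydride, CC(=O)OC(C)=O
Why: Nucleophile-catalysed acylation of the only free hydroxyl; the aldehyde is non-enolisable and both acetals are inert.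

**Step 10**
Reactants: 21 (2S)-2-{7-[(1R,2S)-2-(1,3-dioxolan-2-ylmethyl)-1-formyl-3,3-dimethylcyclohexyl]-2,2-dimethyl-1,3-benzodioxol-4-yl}propyl acetate
Product: 22 (1R,2S)-1-{7-[(2S)-1-acetoxypropan-2-yl]-2,2-dimethyl-1,3-benzodioxol-4-yl}-2-(1,3-dioxolan-2-ylmethyl)-3,3-dimethylcyclohexane-1-carboxylic acid
Conditions: NaClO2, NaH2PO4, 2-methylbut-2-ene (20 equiv), t-BuOH/THF/H2O, 0 °C → rt
Reagents that add atoms: sodium chlorite, [Na+].[O-]Cl=O
Why: Pinnick oxidation works on hindered neopentyl aldehydes; the buffer keeps both acetals and the acetate intact and the alkene scavenger protects the electron-rich arene from HOCl.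

**Step 11**
Reactants: 22 (1R,2S)-1-{7-[(2S)-1-acetoxypropan-2-yl]-2,2-dimethyl-1,3-benzodioxol-4-yl}-2-(1,3-dioxolan-2-ylmethyl)-3,3-dimethylcyclohexane-1-carboxylic acid
Product: 24 CNP0105472.1 ((15S)-16-acetoxycarnosol), via aldehyde acid 23 (not isolated)
Conditions: TFA/H2O (9:1), CH2Cl2 (0.01 M), degassed, 0 °C → rt
Reagents that add atoms: water, O (oxygen of the aldehyde in 23 only)
Why: Acid hydrolysis of both acetals, intramolecular Friedel–Crafts hydroxyalkylation at C8 (para to the C12 hydroxyl) and capture of the benzylic C7 cation by the axial C20 acid; only the bridged lactone with 7S configuration is geometrically possible, and the trans ring fusion follows from step 8.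

**Compound list**
1 | catechol | Oc1ccccc1O | starting material
2 | 2,2-dimethyl-1,3-benzodioxole | CC1(C)Oc2ccccc2O1 | intermediate
3 | 2-bromopropene | CC(Br)=C | starting material
4 | (2,2-dimethyl-1,3-benzodioxol-4-yl)lithium | [Li]c1cccc2OC(C)(C)Oc12 | intermediate
5 | chloro(2,2-dimethyl-1,3-benzodioxol-4-yl)zinc | Cl[Zn]c1cccc2OC(C)(C)Oc12 | intermediate
6 | 2,2-dimethyl-4-(prop-1-en-2-yl)-1,3-benzodioxole | CC(=C)c1cccc2OC(C)(C)Oc12 | intermediate
7 | 2-[(2R)-2-(2,2-dimethyl-1,3-benzodioxol-4-yl)propyl]-4,4,5,5-tetramethyl-1,3,2-dioxaborolane | CC1(C)OB(C[C@@H](C)c2cccc3OC(C)(C)Oc23)OC1(C)C | intermediate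
8 | (2S)-2-(2,2-dimethyl-1,3-benzodioxol-4-yl)propan-1-ol | OC[C@@H](C)c1cccc2OC(C)(C)Oc12 | intermediate
9 | lithium (2S)-2-(7-lithio-2,2-dimethyl-1,3-benzodioxol-4-yl)propan-1-olate | [Li]OC[C@@H](C)c1ccc([Li])c2OC(C)(C)Oc12 | intermediate
10 | 7-[(2S)-1-hydroxypropan-2-yl]-2,2-dimethyl-1,3-benzodioxole-4-carbaldehyde | OC[C@@H](C)c1ccc(C=O)c2OC(C)(C)Oc12 | intermediate
11 | ethynyltrimethylsilane | C#C[Si](C)(C)C | starting material
12 | (2S)-2-{7-[(1R)-1-hydroxy-3-(trimethylsilyl)prop-2-yn-1-yl]-2,2-dimethyl-1,3-benzodioxol-4-yl}propan-1-ol | OC[C@@H](C)c1ccc([C@@H](O)C#C[Si](C)(C)C)c2OC(C)(C)Oc12 | intermediate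
13 | (2S)-2-{7-[(1S)-1-hydroxyprop-2-yn-1-yl]-2,2-dimethyl-1,3-benzodioxol-4-yl}propan-1-ol | OC[C@@H](C)c1ccc([C@@H](O)C#C)c2OC(C)(C)Oc12 | intermediate
14 | 5-bromo-2-methylpent-1-ene | CC(=C)CCCBr | starting material
15 | bromo(4-methylpent-4-en-1-yl)magnesium | CC(=C)CCC[Mg]Br | intermediate
16 | tris(bromomagnesium) species from anti-addition of 15 to 13: Z-alkenylmagnesium bromide (Mg on the terminal alkene carbon, cis to the carbinol carbon and chelated by its alkoxide), both hydroxyls as OMgBr; drawn open-chain | Br[Mg]OC[C@@H](C)c1ccc([C@@H](O[Mg]Br)/C(CCCC(C)=C)=C\[Mg]Br)c2OC(C)(C)Oc12 | intermediate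
17 | (2S)-2-{7-[(1R,2Z)-1-hydroxy-3-iodo-2-(4-methylpent-4-en-1-yl)prop-2-en-1-yl]-2,2-dimethyl-1,3-benzodioxol-4-yl}propan-1-ol | OC[C@@H](C)c1ccc([C@@H](O)/C(CCCC(C)=C)=C\I)c2OC(C)(C)Oc12 | intermediate
18 | bromo(1,3-dioxolan-2-ylmethyl)zinc | Br[Zn]CC1OCCO1 | starting material
19 | (2S)-2-{7-[(1S,2Z)-4-(1,3-dioxolan-2-yl)-1-hydroxy-2-(4-methylpent-4-en-1-yl)but-2-en-1-yl]-2,2-dimethyl-1,3-benzodioxol-4-yl}propan-1-ol | OC[C@@H](C)c1ccc([C@@H](O)/C(CCCC(C)=C)=C\CC3OCCO3)c2OC(C)(C)Oc12 | intermediate
20 | (1R,2S)-2-(1,3-dioxolan-2-ylmethyl)-1-{7-[(2S)-1-hydroxypropan-2-yl]-2,2-dimethyl-1,3-benzodioxol-4-yl}-3,3-dimethylcyclohexane-1-carbaldehyde | OC[C@@H](C)c1ccc([C@@]3(C=O)CCCC(C)(C)[C@@H]3CC4OCCO4)c2OC(C)(C)Oc12 | intermediate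
21 | (2S)-2-{7-[(1R,2S)-2-(1,3-dioxolan-2-ylmethyl)-1-formyl-3,3-dimethylcyclohexyl]-2,2-dimethyl-1,3-benzodioxol-4-yl}propyl acetate | CC(=O)OC[C@@H](C)c1ccc([C@@]3(C=O)CCCC(C)(C)[C@@H]3CC4OCCO4)c2OC(C)(C)Oc12 | intermediate
22 | (1R,2S)-1-{7-[(2S)-1-acetoxypropan-2-yl]-2,2-dimethyl-1,3-benzodioxol-4-yl}-2-(1,3-dioxolan-2-ylmethyl)-3,3-dimethylcyclohexane-1-carboxylic acid | CC(=O)OC[C@@H](C)c1ccc([C@@]3(C(=O)O)CCCC(C)(C)[C@@H]3CC4OCCO4)c2OC(C)(C)Oc12 | intermediate
23 | (1R,2S)-1-{4-[(2S)-1-acetoxypropan-2-yl]-2,3-dihydroxyphenyl}-3,3-dimethyl-2-(2-oxoethyl)cyclohexane-1-carboxylic acid | CC(=O)OC[C@@H](C)c1ccc([C@@]3(C(=O)O)CCCC(C)(C)[C@@H]3CC=O)c(O)c1O | intermediate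
24 | CNP0105472.1, (15S)-16-acetoxycarnosol: (2S)-2-[(4aR,9S,10aS)-5,6-dihydroxy-1,1-dimethyl-12-oxo-2,3,4,9,10,10a-hexahydro-1H-4a,9-(epoxymethano)phenanthren-7-yl]propyl acetate | CC(=O)OC[C@@H](C)c1cc2c(c(O)c1O)[C@@]13CCCC(C)(C)[C@@H]1C[C@@H]2OC3=O | target

**Totals**
Total step count: 11. Longest linear sequence: 11 steps (1 → 24); 3, 11, 14 and 18 enter directly.

**Steps most likely to fail**
The three steps most likely to fail are step 6, step 8 (the proposed new step) and step 11.

Risk at step 6 (carbomagnesiation/iodination): a functionalised primary alkyl Grignard reagent may add sluggishly to a secondary aryl propargylic alcohol with a terminal alkyne, or give mixtures. The fallback for step 6 sets out from 10 and comes back to the route at 19; it brings in the alkyl group by cross-coupling instead of carbometalation.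
- 10 is alkynylated under the conditions of step 5 with 2-(prop-2-yn-1-yl)-1,3-dioxolane in place of 11 to give the internal propargylic alcohol F1.
- Palladium-catalysed syn-hydrostannation (Bu3SnH, PdCl2(PPh3)2, THF, 0 °C) puts tin on the alkyne carbon next to the carbinol and gives the E-alkenylstannane F2.
- Iododestannylation (I2, CH2Cl2, 0 °C) gives the E-2-iodoalkene F3.
- Zinc insertion into 14 (Zn dust, LiCl, THF, 50 °C) gives the alkylzinc bromide F4, and Negishi coupling of F3 with it (PdCl2(dppf), THF, 45 °C) gives 19 with retention of the alkene geometry.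

Risk at step 8 (the proposed cyclisation/1,2-aryl shift): the benzylic allylic alcohol may ionise, the C4 cation may be trapped or eliminate before ring closure, and facial control may be incomplete.

Risk at step 11 (one-pot ring B closure, lactonisation and deprotection): the free catechol aldehyde may oligomerise or the acetate may be lost. The fallback for step 11 sets out from 22 and comes back to the route at 24; it forms the lactone oxidatively.
- 22 is treated with TFA/H2O in CH2Cl2 and then with Et3SiH, so that the benzylic C7 cation formed on ring closure is reduced (ionic hydrogenation) and both acetals are removed, which gives 16-acetoxycarnosic acid F5.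
- Ag2O (Et2O, rt) oxidises the catechol to the ortho-quinone F6.
- On standing in solution this tautomerises to the para-quinone methide, which is captured by the C20 acid on its own face (the known carnosic acid to carnosol conversion) and gives 24.

**Further compounds**
F1 | step 6 | internal propargylic alcohol: (2S)-2-{7-[(1S)-4-(1,3-dioxolan-2-yl)-1-hydroxybut-2-yn-1-yl]-2,2-dimethyl-1,3-benzodioxol-4-yl}propan-1-ol | OC[C@@H](C)c1ccc([C@@H](O)C#CCC3OCCO3)c2OC(C)(C)Oc12
F2 | step 6 | E-alkenylstannane: as 19 but with tributylstannyl in place of the 4-methylpent-4-enyl group (tin cis to the alkene hydrogen, dioxolanylmethyl cis to the carbinol carbon) | OC[C@@H](C)c1ccc([C@@H](O)/C([Sn](CCCC)(CCCC)CCCC)=C\CC3OCCO3)c2OC(C)(C)Oc12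
F3 | step 6 | E-2-iodoalkene: as 19 but with iodine in place of the 4-methylpent-4-enyl group | OC[C@@H](C)c1ccc([C@@H](O)/C(I)=C\CC3OCCO3)c2OC(C)(C)Oc12
F4 | step 6 | alkylzinc bromide: bromo(4-methylpent-4-en-1-yl)zinc | CC(=C)CCC[Zn]Br
F5 | step 11 | 16-acetoxycarnosic acid: (4aR,10aS)-7-[(2S)-1-acetoxypropan-2-yl]-5,6-dihydroxy-1,1-dimethyl-1,3,4,9,10,10a-hexahydrophenanthrene-4a(2H)-carboxylic acid | CC(=O)OC[C@@H](C)c1cc2c(c(O)c1O)[C@@]3(C(=O)O)CCCC(C)(C)[C@@H]3CC2
F6 | step 11 | ortho-quinone of F5 (11,12-dione) | CC(=O)OC[C@@H](C)C1=CC2=C(C(=O)C1=O)[C@@]3(C(=O)O)CCCC(C)(C)[C@@H]3CC2
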